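**Retrosynthetic overview**
- The target is a 5-hydroxy-6,7,8-trimethoxyflavone with a 3',5'-dihydroxy-4'-methoxy B-ring; the last disconnection is a one-pot unmasking of two benzyl ethers and the chelated 5-OMe of flavone 8.
- Ring C (the pyranone) is the only ring built, by iodine/DMSO oxidative cyclisation of 2'-hydroxychalcone 6.
- Chalcone 6 comes from a Claisen–Schmidt condensation of acetophenone 4 (ring A, bought intact) with aldehyde 3 (ring B).
- Aldehyde 3 is the bis-benzyl ether of purchasable 3,5-dihydroxy-4-methoxybenzaldehyde 1.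

Assumption: the target has no stereocentre and is achiral, so "single enantiomer" needs no stereocontrol; compounds 1, 2 and 4 are taken as catalogue chemicals.

**Step 1**
Reactants: 1 3,5-dihydroxy-4-methoxybenzaldehyde; 2 benzyl bromide
Product: 3 3,5-bis(benzyloxy)-4-methoxybenzaldehyde
Conditions: BnBr (2.4 equiv), K2CO3 (4 equiv), DMF, 60 °C
Reagents that add atoms: benzyl bromide, BrCc1ccccc1
Why: Williamson ether synthesis (SN2 O-alkylation of both phenoxides) under carbonate conditions that leave the aldehyde untouched, with no stereocentre formed.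

**Step 2**
Reactants: 3 3,5-bis(benzyloxy)-4-methoxybenzaldehyde; 4 1-(2-hydroxy-3,4,5,6-tetramethoxyphenyl)ethan-1-one
Product: 6 (E)-3-[3,5-bis(benzyloxy)-4-methoxyphenyl]-1-(2-hydroxy-3,4,5,6-tetramethoxyphenyl)prop-2-en-1-one, via aldol adduct 5 (not isolated)
Conditions: KOH (50% aq.), EtOH, rt, 24–48 h; then dilute acid
Reagents that add atoms: none
Why: Claisen–Schmidt (crossed aldol) condensation, in which the methyl ketone enolate adds to the non-enolisable aldehyde and E1cB dehydration of the racemic aldol gives the thermodynamically favoured E-enone, so no stereocentre remains.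

**Step 3**
Reactants: 6 (E)-3-[3,5-bis(benzyloxy)-4-methoxyphenyl]-1-(2-hydroxy-3,4,5,6-tetramethoxyphenyl)prop-2-en-1-one
Product: 8 2-[3,5-bis(benzyloxy)-4-methoxyphenyl]-5,6,7,8-tetramethoxy-4H-chromen-4-one, via flavanone 7 (not isolated)
Conditions: I2 (10 mol%), DMSO, 130 °C
Reagents that add atoms: none
Why: Iodine-catalysed oxidative cyclisation, in which intramolecular oxa-Michael addition of the 2'-OH gives the flavanone and α-iodination/HI elimination dehydrogenates it while DMSO reoxidises HI to I2, so the transient C2 stereocentre is destroyed.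

**Step 4**
Reactants: 8 2-[3,5-bis(benzyloxy)-4-methoxyphenyl]-5,6,7,8-tetramethoxy-4H-chromen-4-one
Product: 10 Gardenin E (5-hydroxy-2-(3,5-dihydroxy-4-methoxyphenyl)-6,7,8-trimethoxy-4H-chromen-4-one), via debenzylated pentamethoxyflavone 9 (not isolated)
Conditions: BCl3 (1 M in CH2Cl2, 6 equiv), pentamethylbenzene (6 equiv), CH2Cl2, −78 °C then 0 °C to rt; aq. HCl work-up
Reagents that add atoms: none
Why: Lewis-acid ether cleavage, in which BCl3 removes the benzyl ethers at low temperature (benzyl cation trapped by pentamethylbenzene) and on warming cleaves only the 5-OMe through its six-membered boron chelate with the C4 carbonyl, leaving the non-chelated 6-, 7-, 8- and 4'-OMe groups.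

**Compound list**
1 | 3,5-dihydroxy-4-methoxybenzaldehyde | COc1c(O)cc(C=O)cc1O | starting material
2 | benzyl bromide | BrCc1ccccc1 | starting material
3 | 3,5-bis(benzyloxy)-4-methoxybenzaldehyde | COc1c(OCc2ccccc2)cc(C=O)cc1OCc1ccccc1 | intermediate
4 | 1-(2-hydroxy-3,4,5,6-tetramethoxyphenyl)ethan-1-one (2'-hydroxy-3',4',5',6'-tetramethoxyacetophenone) | CC(=O)c1c(O)c(OC)c(OC)c(OC)c1OC | starting material
5 | aldol adduct, rac-3-[3,5-bis(benzyloxy)-4-methoxyphenyl]-3-hydroxy-1-(2-hydroxy-3,4,5,6-tetramethoxyphenyl)propan-1-one | COc1c(OCc2ccccc2)cc(C(O)CC(=O)c2c(O)c(OC)c(OC)c(OC)c2OC)cc1OCc1ccccc1 | intermediate (not isolated)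
6 | (E)-3-[3,5-bis(benzyloxy)-4-methoxyphenyl]-1-(2-hydroxy-3,4,5,6-tetramethoxyphenyl)prop-2-en-1-one | COc1c(OCc2ccccc2)cc(/C=C/C(=O)c2c(O)c(OC)c(OC)c(OC)c2OC)cc1OCc1ccccc1 | intermediate
7 | flavanone, rac-2-[3,5-bis(benzyloxy)-4-methoxyphenyl]-5,6,7,8-tetramethoxychroman-4-one | COc1c(OCc2ccccc2)cc(C2CC(=O)c3c(OC)c(OC)c(OC)c(OC)c3O2)cc1OCc1ccccc1 | intermediate (not isolated)
8 | 2-[3,5-bis(benzyloxy)-4-methoxyphenyl]-5,6,7,8-tetramethoxy-4H-chromen-4-one | COc1c(OCc2ccccc2)cc(-c2cc(=O)c3c(OC)c(OC)c(OC)c(OC)c3o2)cc1OCc1ccccc1 | intermediate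
9 | debenzylated pentamethoxyflavone, 2-(3,5-dihydroxy-4-methoxyphenyl)-5,6,7,8-tetramethoxy-4H-chromen-4-one (held in the flask as its boron esters, drawn as the free phenol) | COc1c(O)cc(-c2cc(=O)c3c(OC)c(OC)c(OC)c(OC)c3o2)cc1O | intermediate (not isolated)
10 | Gardenin E, 5-hydroxy-2-(3,5-dihydroxy-4-methoxyphenyl)-6,7,8-trimethoxy-4H-chromen-4-one (achiral) | COc1c(O)cc(-c2cc(=O)c3c(O)c(OC)c(OC)c(OC)c3o2)cc1O | target

**Total step count:** 4
**Longest linear sequence:** 4 steps (1 → 3 → 6 → 8 → 10)

**Three steps most likely to fail, with fallbacks**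

Step 4 (global BCl3 deprotection). The risks are over-demethylation at 6-OMe or at the 4'-OMe flanked by two O–B groups, and C-benzylation of the electron-rich rings. The fallback separates the two cleavages. It sets out from 8 and comes back at 10. Hydrogenolysis of 8 (H2 1 atm, 10% Pd/C, EtOAc/MeOH, rt) gives 9, this time isolated. Chelation-controlled demethylation of 9 with anhydrous AlCl3 in MeCN (rt to 50 °C, then warm dilute HCl) then cleaves only the 5-OMe and gives 10. No compound outside the list is made (F0).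

Step 3 (I2/DMSO oxidative cyclisation). The risks are ring iodination of the alkoxy-rich aryl groups and HI-induced loss of benzyl at 130 °C. The fallback separates ring closure from dehydrogenation and uses no iodine. It sets out from 6 and comes back at 8. Chalcone 6 is isomerised to flavanone 7 (NaOAc, EtOH, reflux; favoured because the 6'-OMe twists the enone) and 7 is isolated. Flavanone 7 is then dehydrogenated with DDQ in refluxing dioxane to 8. No compound outside the list is made (F0).

Step 2 (Claisen–Schmidt condensation). The acetophenone is hindered and electron-rich, so the reaction may be slow, may stall with Cannizzaro loss of 3, or may give chalcone/flavanone mixtures (these would still feed step 3). The fallback is a Baker–Venkataraman route that avoids the chalcone altogether. It sets out from 3 and 4 and comes back at 8, so it also bypasses step 3. Pinnick oxidation of 3 (NaClO2, NaH2PO4, 2-methyl-2-butene, t-BuOH/H2O) gives 3,5-bis(benzyloxy)-4-methoxybenzoic acid F1. Esterification of F1 with phenol 4 (EDC·HCl, DMAP, CH2Cl2) gives 2-acetyl-3,4,5,6-tetramethoxyphenyl 3,5-bis(benzyloxy)-4-methoxybenzoate F2. Baker–Venkataraman acyl shift (KOH, pyridine, 50 °C) gives 1-[3,5-bis(benzyloxy)-4-methoxyphenyl]-3-(2-hydroxy-3,4,5,6-tetramethoxyphenyl)propane-1,3-dione F3. Cyclodehydration of F3 (cat. TsOH, toluene, reflux) gives 8.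

**Further compounds**
F1 | step 2 | 3,5-bis(benzyloxy)-4-methoxybenzoic acid | COc1c(OCc2ccccc2)cc(C(=O)O)cc1OCc1ccccc1
F2 | step 2 | 2-acetyl-3,4,5,6-tetramethoxyphenyl 3,5-bis(benzyloxy)-4-methoxybenzoate | COc1c(OCc2ccccc2)cc(C(=O)Oc2c(C(C)=O)c(OC)c(OC)c(OC)c2OC)cc1OCc1ccccc1
F3 | step 2 | 1-[3,5-bis(benzyloxy)-4-methoxyphenyl]-3-(2-hydroxy-3,4,5,6-tetramethoxyphenyl)propane-1,3-dione | COc1c(OCc2ccccc2)cc(C(=O)CC(=O)c2c(O)c(OC)c(OC)c(OC)c2OC)cc1OCc1ccccc1
F0 | step 3 | none | none
F0 | step 4 | none | none
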